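Germacrane numbering is used for all main-line compounds, the six-membered ones included: C1 carries the isopropenyl group (C10, C9, C14), C3 the oxygen, C4 the methyl group C15, C6 is the carbinol or carbonyl carbon, and C7, C8, C11, C12 come from the alkenyl unit. β is the face of the ten-membered ring on which C11 leaves C7.

## Analysis of the target

The target is a heliangolide-type germacranolide: a ten-membered carbocycle (C1–C10) trans-fused at C6–C7 to an α-methylene-γ-butyrolactone (O–C6, C7, C11=C13, C12). The ring carries a Z-trisubstituted olefin C4=C5, a 1,10-epoxide, a benzoate on C3 and a (2R,3R)-epoxyangelate on C8; the ring configuration is 1R,3S,6R,7R,8R,10R. H6 and H7 are anti (trans-lactone), O8 is cis to C11 across C7–C8, O3 lies on the same β face as O8, and the epoxide is the trans epoxide of an E olefin with C14 on the β face. The methylene lactone is a Michael acceptor, both trisubstituted epoxides are acid-labile (the ring epoxide transannularly), and the two esters rule out strong base or nucleophiles late in the route. The difficulty is a medium ring with two olefins of opposite geometry, three contiguous stereocentres C6–C8 on a flexible ring, and their relation to the remote C3 and C1/C10. The feature the strategy rests on is the array C4=C5–C6(O)–C7–C8–C9–C10=C1: C4=C5 is cis as in a cyclohexene, C6 is oxygenated, and C1=C10 (the epoxide precursor) is E. That array is a cyclodeca-1(10),4-dien-6-one, the product of an oxy-Cope ring expansion of a cyclohex-2-enol bearing alkenyl groups on C6 and C1. In that reading C8 is the former terminus of an enol ether and C7 the enolate carbon, so both are set in the ring-forming event.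

## Retrosynthetic reasoning

45 to 44: the C1–O and C10–O bonds are cut last. The epoxide is the most acid-sensitive group, and C1=C10 is the only electron-rich olefin in 44, so a peracid should address it alone; the forward step must attack the face that gives the 1β,10α epoxide.

44 to 37 and 42: the C8–O acyl bond is cut. Bringing the epoxyangelate in as the preformed acid 42 keeps its two stereocentres independent of the core; 42 goes back through 40 and 39 to angelic acid 38 by a tartrate-controlled epoxidation of the Z allylic alcohol.

37 to 34: the C3 benzoate and the free C8 hydroxyl are traced to a silyl ether and a 4-methoxybenzyl ether. Both esters must come after the strongly basic methylenation, and the two ethers can be removed in turn without acid strong enough to harm the diene.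

34 to 30 to 27 to 25: C11=C13 is cut to the saturated lactone 30, the O6–C12 acyl bond to the 6,12-diol 27, and the C6 carbinol to the ketone 25. The C8 oxygen stays masked throughout so that only the 6,12-lactone can close. The forward reduction has to deliver hydride so that O6 ends anti to C11.

25 to 22: the key disconnection cuts C8–C9 and rejoins C1–C6. This turns the ten-membered ring, its E and Z olefins and the C7/C8 pair into a cyclohexenol with two trans alkenyl groups, in which only C1, C3 and C6 are stereogenic. The forward reaction must pass through one chair and protonate the enolate on one face.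

22 to 7 and 19: the C6–C7 bond is cut to the enone 7 and the alkenyl iodide 19 (through 20 and 21). The E geometry of 19 is essential, because it places the enol ether oxygen equatorial in the chair.

19 to 17 to 14 and 9: the iodide comes from syn hydrometalation of the alkynyl ether 17, which puts the metal trans to oxygen. Elimination routes to 2-halo enol ethers would favour halogen cis to oxygen. 17 is assembled from 10, 11 and 8.

7 to 6 to 5 to 1: the C6 carbonyl is introduced by allylic C–H oxidation of the silyl ether 6, and the C3 oxygen is the carbonyl oxygen of (R)-carvone 1 after reduction and inversion. An enolisation-based γ-oxygenation of an enone lacking the C3 oxygen would pass through the C1 enolate and erase the stereocentre that controls the chair; the carvone route avoids any enolate at C1.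

## Alternatives that were turned down

Alternative 1: Disconnection of the lactone O–C6 bond on a fully elaborated ten-membered ring. An amidyl radical on a C12 carboxamide nitrogen would abstract the allylic C6 hydrogen through a six-membered transition state; oxidation of the allylic radical, capture by the amide oxygen and hydrolysis would give the saturated lactone A1. In its favour, no C6 oxygen has to be carried, and the 1,5-hydrogen transfer is geometrically ideal; on economy of oxidation-state changes at C6 it is stronger than the chosen route. Against it, the C6 radical is delocalised to C4, so the Z geometry of C4=C5 and the site of C–O bond formation are at risk. The photolysis would have to tolerate two epoxides and two esters. A1 still lacks C11=C13, and enolate methylenation next to a benzoate and an epoxy ester is unattractive. Above all, the step does not build the ring: the ten-membered carbocycle with its olefin geometry, epoxide, C3 and C8 centres must already exist. The chosen strategy offers ring, C6 oxygen and the C7/C8 pair in one step.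

Alternative 2: Disconnection of C4–C5 and C1–C10 as a cyclobutane. A cyclohexenone olefin and a cyclobutene olefin would be joined by [2+2] photocycloaddition to the cis-anti-cis tricycle A2; thermal opening of the central four-membered ring of A2 would then unveil the ten-membered 1,5-diene. In its favour, C7 and C8 are set on a rigid six-membered ring before expansion, and the C7 arm arrives at the carboxylate oxidation level; on these two points it is as strong or stronger. Against it, head-to-head versus head-to-tail regiochemistry and facial selectivity of the photoaddition must both be right. The cycloreversion needs temperatures near 200 °C, at which 1,5-dienes of this kind go on to divinylcyclohexanes. The 4Z/1(10)E geometry is not dictated by a single transition state, and more stereocentres must be made beforehand. The chosen route runs at or below room temperature and derives both olefin geometries from one chair.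

Alternative 3: Disconnection of C7–C8 by radical macrocyclisation. A C8 acyl radical would add to C7 of a butenolide bearing a stannylmethyl group on C11; loss of the tin radical would form C11=C13 and give the 8-oxo lactone A3. In its favour, the methylene lactone, epoxide, benzoate and Z olefin are all in place, so the endgame is the shortest of all; on convergence and late-stage step count it is stronger. Against it, a ten-membered ring must close by attack on a substituted olefinic carbon under high dilution. The new C7 centre is set relative to C6 without a clear control element. C7 in A3 is α to a ketone and γ to the lactone carbonyl, so epimerisation and migration of the exocyclic olefin threaten. The 8-ketone must then be reduced to the 8β alcohol on a flexible ring. The chosen strategy fixes C8 and C7 by the pericyclic geometry.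

Key step: step 11

Assumption: hydrozirconation of the internal alkynyl ether 17 is taken to place zirconium on the carbon remote from oxygen (hydride to the oxygen-bearing carbon), as with terminal alkoxyalkynes.

Remark: 29 is drawn without configuration at C12, and 32 and 33 without configuration at C11; these centres are lost again in the same step.

## Route

Step 1
Reactants: 1 (R)-(−)-carvone
Product: 2 (1R,5R)-cis-carveol
Conditions: NaBH4, CeCl3·7H2O, MeOH, 0 °C
Reagents that add atoms: none
Why: Luche reduction gives clean 1,2-reduction, with hydride entering anti to the isopropenyl-bearing side to give the cis alcohol. The carbinol configuration is corrected in step 2.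

Step 2
Reactants: 2 (1R,5R)-cis-carveol
Product: 4 (1S,5R)-trans-carveyl 4-nitrobenzoate, via carveyloxyphosphonium salt 3 (not isolated)
Conditions: PPh3, diisopropyl azodicarboxylate, 4-nitrobenzoic acid, THF, 0 °C to rt
Reagents that add atoms: 4-nitrobenzoic acid, OC(=O)c1ccc(cc1)[N+](=O)[O-]
Why: Mitsunobu reaction: SN2 displacement of the alkoxyphosphonium group by the carboxylate inverts the carbinol centre to S, the C3 configuration of the target. The acidic nitrobenzoic acid keeps elimination and SN2′ attack down.

Step 3
Reactants: 4 (1S,5R)-trans-carveyl 4-nitrobenzoate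
Product: 5 (1S,5R)-trans-carveol
Conditions: K2CO3 (cat.), MeOH, rt
Reagents that add atoms: none
Why: Base-catalysed transesterification of an activated aryl ester; no stereocentre is touched.

Step 4
Reactants: 5 (1S,5R)-trans-carveol
Product: 6 (1S,5R)-trans-carveyl tert-butyldimethylsilyl ether
Conditions: TBSCl, imidazole, DMF, rt
Reagents that add atoms: tert-butyldimethylsilyl chloride, CC(C)(C)[Si](C)(C)Cl
Why: Standard silylation; the silyl ether withstands the organometallic, KH and hydride steps, and its bulk shields the C3–H bond in step 5.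

Step 5
Reactants: 6 (1S,5R)-trans-carveyl tert-butyldimethylsilyl ether
Product: 7 (4S,6R)-4-(tert-butyldimethylsilyloxy)-3-methyl-6-(prop-1-en-2-yl)cyclohex-2-en-1-one
Conditions: Rh2(cap)4 (cap = caprolactamate, 1 mol %), t-BuOOH (70% in water), NaHCO3, CH2Cl2, rt
Reagents that add atoms: tert-butyl hydroperoxide, CC(C)(C)OO
Why: Allylic C–H oxidation of a trisubstituted cycloalkene to the enone through the tert-butylperoxyl radical chain. C6 is the only ring allylic methylene, the other allylic ring hydrogen (C3–H) being tertiary and shielded by the silyl group. The non-basic medium leaves the C1 centre next to the new carbonyl intact.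

Step 6
Reactants: 8 2-(tert-butyldimethylsilyloxy)ethanol
Product: 9 2-(tert-butyldimethylsilyloxy)ethyl trifluoromethanesulfonate
Conditions: Tf2O, 2,6-lutidine, CH2Cl2, −78 °C
Reagents that add atoms: trifluoromethanesulfonic anhydride, O=S(=O)(OS(=O)(=O)C(F)(F)F)C(F)(F)F
Why: Triflation of a primary alcohol with a hindered base at low temperature; the triflate is used at once as the electrophile for step 8.

Step 7
Reactants: 10 4-methoxybenzyl alcohol; 11 trichloroethylene
Product: 14 (E)-1,2-dichlorovinyl 4-methoxybenzyl ether, via potassium 4-methoxybenzyl oxide 12 (not isolated), via dichloroacetylene 13 (not isolated)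
Conditions: KH, THF, 0 °C to rt
Reagents that add atoms: none
Why: The alkoxide dehydrochlorinates trichloroethylene to dichloroacetylene and then adds to it in an anti sense, the established entry to alkynyl ethers; the E-dichlorovinyl ether results.

Step 8
Reactants: 14 (E)-1,2-dichlorovinyl 4-methoxybenzyl ether; 9 2-(tert-butyldimethylsilyloxy)ethyl trifluoromethanesulfonate
Product: 17 tert-butyl{[4-(4-methoxybenzyloxy)but-3-yn-1-yl]oxy}dimethylsilane, via chloroethynyl ether 15 (not isolated), via lithium alkoxyacetylide 16 (not isolated)
Conditions: n-BuLi (2.2 equiv), THF, −78 to −40 °C; then 9, −78 to −20 °C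
Reagents that add atoms: none
Why: Elimination of LiCl and chlorine–lithium exchange give the lithium alkoxyacetylide, which is alkylated by the primary triflate in an SN2 reaction. The product is kept at or below room temperature because benzyl-type alkynyl ethers rearrange on heating.

Step 9
Reactants: 17 tert-butyl{[4-(4-methoxybenzyloxy)but-3-yn-1-yl]oxy}dimethylsilane
Product: 19 (E)-tert-butyl{[3-iodo-4-(4-methoxybenzyloxy)but-3-en-1-yl]oxy}dimethylsilane, via alkenylzirconocene chloride 18 (not isolated)
Conditions: Cp2Zr(H)Cl, THF, rt; then I2, −78 °C, dark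
Reagents that add atoms: iodine, II
Why: Hydrozirconation is a syn addition, so zirconium on C7 ends cis to the new C8 hydrogen and trans to oxygen; iodinolysis proceeds with retention. This gives the E iodide, the geometry that places oxygen equatorial in the chair of step 11.

Step 10
Reactants: 19 (E)-tert-butyl{[3-iodo-4-(4-methoxybenzyloxy)but-3-en-1-yl]oxy}dimethylsilane; 7 (4S,6R)-4-(tert-butyldimethylsilyloxy)-3-methyl-6-(prop-1-en-2-yl)cyclohex-2-en-1-one
Product: 22 (1R,4S,6R)-4-(tert-butyldimethylsilyloxy)-1-[(E)-4-(tert-butyldimethylsilyloxy)-1-(4-methoxybenzyloxy)but-1-en-2-yl]-3-methyl-6-(prop-1-en-2-yl)cyclohex-2-en-1-ol, via alkenyllithium 20 (not isolated), via alkenylcerium dichloride 21 (not isolated)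
Conditions: t-BuLi (2 equiv), Et2O, −78 °C; CeCl3, THF, −78 °C; then 7, −78 °C; aq. NH4Cl
Reagents that add atoms: none
Why: Iodine–lithium exchange with retention at −78 °C keeps the trans-β-alkoxy alkenyllithium from losing lithium alkoxide, and transmetalation to cerium suppresses enolisation at the doubly activated C1–H. 1,2-Addition anti to the adjacent isopropenyl group (Felkin–Anh, through the half-chair with pseudoaxial isopropenyl and pseudoequatorial silyloxy) should set C6 with the two alkenyl groups trans.

Step 11
Reactants: 22 (1R,4S,6R)-4-(tert-butyldimethylsilyloxy)-1-[(E)-4-(tert-butyldimethylsilyloxy)-1-(4-methoxybenzyloxy)but-1-en-2-yl]-3-methyl-6-(prop-1-en-2-yl)cyclohex-2-en-1-ol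
Product: 25 3β,12-bis(tert-butyldimethylsilyloxy)-8β-(4-methoxybenzyloxy)-7αH-germacra-1(10)E,4Z-dien-6-one, via potassium alkoxide 23 (not isolated), via potassium enolate 24 (not isolated)
Conditions: KH, 18-crown-6, THF, 0 °C to rt; cool to −78 °C, AcOH in THF
Reagents that add atoms: none
Why: KH with 18-crown-6 gives the free alkoxide 23, which undergoes a concerted [3,3] shift through a chair: C8–C9 forms while C1–C6 breaks, and the six-membered ring opens into the ten-membered potassium enolate 24, which is protonated on carbon at C7. The closest known reaction type is the anionic oxy-Cope rearrangement of 1,2-dialkenylcyclohexanols and -cyclohexenols to cyclodec-5-enones. The ten-membered ring arises by ring expansion (C7–C8–C9–C10 is inserted between C6 and C1 through a six-membered pericyclic array), not by end-to-end cyclisation. With the alkenyl groups trans-diequatorial, C2 is equatorial on the chair, so C1=C10 forms E, and the ring olefin is carried over as 4Z. C8 is controlled by the sense of the chair, which is fixed by C1 (R), together with the E enol ether, which keeps the oxygen equatorial; this gives the 8β oxygen relative to the untouched C3. C7 is set by protonation of the enolate on its outer face, the inner face lying across the ring from C1=C10, which places C11 cis to O8. The step needs the shift to run through the two exocyclic alkenyl groups and not through the ring olefin (which would require a bridged boat), and it needs the β-alkoxy enolate to survive: the equatorial C8–O bond lies near the nodal plane of the enolate, and the cold quench forestalls E1cB loss of 4-methoxybenzyl oxide.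

Step 12
Reactants: 25 3β,12-bis(tert-butyldimethylsilyloxy)-8β-(4-methoxybenzyloxy)-7αH-germacra-1(10)E,4Z-dien-6-one
Product: 26 3β,12-bis(tert-butyldimethylsilyloxy)-8β-(4-methoxybenzyloxy)-7αH-germacra-1(10)E,4Z-dien-6α-ol
Conditions: NaBH4, CeCl3·7H2O, MeOH/THF, −78 °C
Reagents that add atoms: none
Why: Luche 1,2-reduction of the Z-enone at low temperature, run at once so that the β-alkoxy ketone neither eliminates nor epimerises at C7. Hydride should attack the exposed outer face of the carbonyl, giving the 6α alcohol with O6 anti to C11, as the trans-lactone requires.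

Step 13
Reactants: 26 3β,12-bis(tert-butyldimethylsilyloxy)-8β-(4-methoxybenzyloxy)-7αH-germacra-1(10)E,4Z-dien-6α-ol
Product: 27 3β-(tert-butyldimethylsilyloxy)-8β-(4-methoxybenzyloxy)-7αH-germacra-1(10)E,4Z-diene-6α,12-diol
Conditions: HF·pyridine, pyridine, THF, 0 °C
Reagents that add atoms: none
Why: Buffered HF·pyridine cleaves the primary silyl ether much faster than the secondary allylic one at C3, which is hindered by the C4 methyl group. The buffer protects the 1,5-diene from protonation.

Step 14
Reactants: 27 3β-(tert-butyldimethylsilyloxy)-8β-(4-methoxybenzyloxy)-7αH-germacra-1(10)E,4Z-diene-6α,12-diol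
Product: 30 3β-(tert-butyldimethylsilyloxy)-8β-(4-methoxybenzyloxy)germacra-1(10)E,4Z-dien-12,6α-olide (6βH,7αH; trans-fused), via hydroxy aldehyde 28 (not isolated), via lactol 29 (not isolated)
Conditions: TEMPO (cat.), PhI(OAc)2, CH2Cl2, rt
Reagents that add atoms: none
Why: The oxoammonium oxidant takes the primary alcohol selectively to the aldehyde, which O6 traps as the lactol; this is oxidised on to the γ-lactone. Because O8 is masked, only the 6,12-lactone can form.

Step 15
Reactants: 30 3β-(tert-butyldimethylsilyloxy)-8β-(4-methoxybenzyloxy)germacra-1(10)E,4Z-dien-12,6α-olide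
Product: 34 3β-(tert-butyldimethylsilyloxy)-8β-(4-methoxybenzyloxy)germacra-1(10)E,4Z,11(13)-trien-12,6α-olide, via lithium enolate 31 (not isolated), via Mannich base 32 (not isolated), via ammonium iodide 33 (not isolated)
Conditions: LiN(SiMe3)2, THF, −78 °C; CH2=NMe2+ I−, −78 to 0 °C; MeI, MeOH, rt; aq. NaHCO3, CH2Cl2
Reagents that add atoms: dimethylmethyleneiminium iodide, C=[N+](C)C.[I-]
Why: Mannich reaction of the lactone enolate, N-methylation and elimination of trimethylamine is the standard α-methylenation of γ-lactones. C11 becomes sp2, so its transient configuration is immaterial, and the enolate has no leaving group on C7.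

Step 16
Reactants: 34 3β-(tert-butyldimethylsilyloxy)-8β-(4-methoxybenzyloxy)germacra-1(10)E,4Z,11(13)-trien-12,6α-olide
Product: 35 3β-hydroxy-8β-(4-methoxybenzyloxy)germacra-1(10)E,4Z,11(13)-trien-12,6α-olide
Conditions: HF·pyridine, THF, 0 °C to rt
Reagents that add atoms: none
Why: Acidic fluoride removes the remaining silyl ether without the basic conditions that would invite conjugate addition to the methylene lactone.

Step 17
Reactants: 35 3β-hydroxy-8β-(4-methoxybenzyloxy)germacra-1(10)E,4Z,11(13)-trien-12,6α-olide
Product: 36 3β-benzoyloxy-8β-(4-methoxybenzyloxy)germacra-1(10)E,4Z,11(13)-trien-12,6α-olide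
Conditions: BzCl, pyridine, DMAP (cat.), CH2Cl2, 0 °C
Reagents that add atoms: benzoyl chloride, O=C(Cl)c1ccccc1
Why: Acylation of the allylic alcohol at oxygen; the C3 configuration is retained.

Step 18
Reactants: 36 3β-benzoyloxy-8β-(4-methoxybenzyloxy)germacra-1(10)E,4Z,11(13)-trien-12,6α-olide
Product: 37 3β-benzoyloxy-8β-hydroxygermacra-1(10)E,4Z,11(13)-trien-12,6α-olide
Conditions: DDQ, CH2Cl2/pH 7 buffer, 0 °C to rt
Reagents that add atoms: none
Why: Oxidative cleavage of the 4-methoxybenzyl ether under neutral buffered conditions. The benzoate, the methylene lactone and the olefins are not electron-rich enough to compete, and the absence of base keeps O8 from attacking the lactone.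

Step 19
Reactants: 38 angelic acid
Product: 39 (Z)-2-methylbut-2-en-1-ol
Conditions: LiAlH4, Et2O, 0 °C
Reagents that add atoms: none
Why: Hydride reduction of the conjugated acid to the allylic alcohol at low temperature, where the Z olefin does not isomerise.

Step 20
Reactants: 39 (Z)-2-methylbut-2-en-1-ol
Product: 40 [(2S,3R)-2,3-dimethyloxiran-2-yl]methanol
Conditions: Ti(OiPr)4, L-(+)-diisopropyl tartrate, t-BuOOH, 4 Å sieves, CH2Cl2, −20 °C
Reagents that add atoms: tert-butyl hydroperoxide, CC(C)(C)OO
Why: Sharpless asymmetric epoxidation: the L-(+)-tartrate complex delivers oxygen to the olefin face that gives the (2S,3R) epoxy alcohol. The Z geometry is carried into the cis relation of C1 and the C3 methyl group.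

Step 21
Reactants: 40 [(2S,3R)-2,3-dimethyloxiran-2-yl]methanol
Product: 42 (2R,3R)-2,3-dimethyloxirane-2-carboxylic acid, via epoxy aldehyde 41 (not isolated)
Conditions: TEMPO (cat.), NaOCl (cat.), NaClO2, MeCN/phosphate buffer pH 6.7, rt
Reagents that add atoms: sodium chlorite, [Na+].[O-]Cl=O
Why: The oxoammonium/chlorite oxidation takes the primary alcohol through the aldehyde to the acid in a near-neutral buffer that does not open the epoxide. No stereocentre is touched; only the descriptor at C2 changes.

Step 22
Reactants: 37 3β-benzoyloxy-8β-hydroxygermacra-1(10)E,4Z,11(13)-trien-12,6α-olide; 42 (2R,3R)-2,3-dimethyloxirane-2-carboxylic acid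
Product: 44 3β-benzoyloxy-8β-[(2R,3R)-2,3-dimethyloxirane-2-carbonyloxy]germacra-1(10)E,4Z,11(13)-trien-12,6α-olide, via mixed anhydride 43 (not isolated)
Conditions: 2,4,6-trichlorobenzoyl chloride, Et3N, THF, rt; then 37, DMAP, toluene, rt
Reagents that add atoms: none
Why: Yamaguchi esterification: DMAP attacks the mixed anhydride at the aliphatic carbonyl, and the acylpyridinium acylates the hindered 8β alcohol at oxygen with retention. Rapid acylation should outrun translactonisation to O8.

Step 23
Reactants: 44 3β-benzoyloxy-8β-[(2R,3R)-2,3-dimethyloxirane-2-carbonyloxy]germacra-1(10)E,4Z,11(13)-trien-12,6α-olide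
Product: 45 target CNP0324463.6, 3β-benzoyloxy-8β-[(2R,3R)-2,3-dimethyloxirane-2-carbonyloxy]-1β,10α-epoxygermacra-4Z,11(13)-dien-12,6α-olide
Conditions: mCPBA, NaHCO3, CH2Cl2, 0 °C
Reagents that add atoms: 3-chloroperoxybenzoic acid, OOC(=O)c1cccc(Cl)c1
Why: Prilezhaev epoxidation: C1=C10 is the only electron-rich olefin (C4=C5 lies between two acyloxy-bearing carbons and C11=C13 is conjugated). Syn addition to the E olefin gives the trans epoxide, and attack on the exposed face of the conformer with C14 on the β face should give the 1β,10α (1R,10R) isomer.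

## Compound list

1 | (R)-(−)-carvone | C=C(C)[C@H]1CC(=O)C(C)=CC1 | starting material
2 | (1R,5R)-cis-carveol | C=C(C)[C@H]1C[C@@H](O)C(C)=CC1 | intermediate
3 | cis-carveyloxytriphenylphosphonium 4-nitrobenzoate | C=C(C)[C@H]1C[C@@H](O[P+](c2ccccc2)(c2ccccc2)c2ccccc2)C(C)=CC1.[O-]C(=O)c1ccc(cc1)[N+](=O)[O-] | intermediate
4 | (1S,5R)-trans-carveyl 4-nitrobenzoate | C=C(C)[C@H]1C[C@H](OC(=O)c2ccc(cc2)[N+](=O)[O-])C(C)=CC1 | intermediate
5 | (1S,5R)-trans-carveol | C=C(C)[C@H]1C[C@H](O)C(C)=CC1 | intermediate
6 | (1S,5R)-trans-carveyl tert-butyldimethylsilyl ether | C=C(C)[C@H]1C[C@H](O[Si](C)(C)C(C)(C)C)C(C)=CC1 | intermediate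
7 | (4S,6R)-4-(tert-butyldimethylsilyloxy)-3-methyl-6-(prop-1-en-2-yl)cyclohex-2-en-1-one | C=C(C)[C@H]1C[C@H](O[Si](C)(C)C(C)(C)C)C(C)=CC1=O | intermediate
8 | 2-(tert-butyldimethylsilyloxy)ethanol | OCCO[Si](C)(C)C(C)(C)C | starting material
9 | 2-(tert-butyldimethylsilyloxy)ethyl trifluoromethanesulfonate | O=S(=O)(OCCO[Si](C)(C)C(C)(C)C)C(F)(F)F | intermediate
10 | 4-methoxybenzyl alcohol | COc1ccc(CO)cc1 | starting material
11 | trichloroethylene | ClC=C(Cl)Cl | starting material
12 | potassium 4-methoxybenzyl oxide | COc1ccc(C[O-])cc1.[K+] | intermediate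
13 | dichloroacetylene | ClC#CCl | intermediate
14 | (E)-1,2-dichlorovinyl 4-methoxybenzyl ether | Cl/C=C(Cl)\OCc1ccc(OC)cc1 | intermediate
15 | chloroethynyl 4-methoxybenzyl ether | ClC#COCc1ccc(OC)cc1 | intermediate
16 | lithium (4-methoxybenzyloxy)acetylide | [Li]C#COCc1ccc(OC)cc1 | intermediate
17 | tert-butyl{[4-(4-methoxybenzyloxy)but-3-yn-1-yl]oxy}dimethylsilane | COc1ccc(COC#CCCO[Si](C)(C)C(C)(C)C)cc1 | intermediate
18 | (E)-alkenylzirconocene chloride (Zr on C7, trans to oxygen; cyclopentadienyl rings drawn σ-bonded) | Cl[Zr](C1C=CC=C1)(C1C=CC=C1)/C(CCO[Si](C)(C)C(C)(C)C)=C/OCc1ccc(OC)cc1 | intermediate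
19 | (E)-tert-butyl{[3-iodo-4-(4-methoxybenzyloxy)but-3-en-1-yl]oxy}dimethylsilane | I/C(CCO[Si](C)(C)C(C)(C)C)=C/OCc1ccc(OC)cc1 | intermediate
20 | (E)-alkenyllithium from 19 | [Li]/C(CCO[Si](C)(C)C(C)(C)C)=C/OCc1ccc(OC)cc1 | intermediate
21 | (E)-alkenylcerium dichloride | Cl[Ce](Cl)/C(CCO[Si](C)(C)C(C)(C)C)=C/OCc1ccc(OC)cc1 | intermediate
22 | (1R,4S,6R)-4-(tert-butyldimethylsilyloxy)-1-[(E)-4-(tert-butyldimethylsilyloxy)-1-(4-methoxybenzyloxy)but-1-en-2-yl]-3-methyl-6-(prop-1-en-2-yl)cyclohex-2-en-1-ol (alkenyl groups trans) | C=C(C)[C@H]1C[C@H](O[Si](C)(C)C(C)(C)C)C(C)=C[C@]1(O)/C(CCO[Si](C)(C)C(C)(C)C)=C/OCc2ccc(OC)cc2 | intermediate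
23 | potassium alkoxide of 22 | C=C(C)[C@H]1C[C@H](O[Si](C)(C)C(C)(C)C)C(C)=C[C@]1([O-])/C(CCO[Si](C)(C)C(C)(C)C)=C/OCc2ccc(OC)cc2.[K+] | intermediate
24 | ten-membered potassium enolate (C6=C7, C5 and C8 trans; 1(10)E,4Z) | CC(C)(C)[Si](C)(C)OCC/C1=C([O-])\C=C(\C)[C@@H](O[Si](C)(C)C(C)(C)C)C/C=C(\C)C[C@H]1OCc2ccc(OC)cc2.[K+] | intermediate
25 | 3β,12-bis(tert-butyldimethylsilyloxy)-8β-(4-methoxybenzyloxy)-7αH-germacra-1(10)E,4Z-dien-6-one | CC(C)(C)[Si](C)(C)OCC[C@H]1C(=O)/C=C(/C)[C@@H](O[Si](C)(C)C(C)(C)C)C/C=C(\C)C[C@H]1OCc2ccc(OC)cc2 | intermediate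
26 | 3β,12-bis(tert-butyldimethylsilyloxy)-8β-(4-methoxybenzyloxy)-7αH-germacra-1(10)E,4Z-dien-6α-ol | CC(C)(C)[Si](C)(C)OCC[C@H]1[C@H](O)/C=C(/C)[C@@H](O[Si](C)(C)C(C)(C)C)C/C=C(\C)C[C@H]1OCc2ccc(OC)cc2 | intermediate
27 | 3β-(tert-butyldimethylsilyloxy)-8β-(4-methoxybenzyloxy)-7αH-germacra-1(10)E,4Z-diene-6α,12-diol | OCC[C@H]1[C@H](O)/C=C(/C)[C@@H](O[Si](C)(C)C(C)(C)C)C/C=C(\C)C[C@H]1OCc2ccc(OC)cc2 | intermediate
28 | 6α-hydroxy 12-aldehyde | O=CC[C@H]1[C@H](O)/C=C(/C)[C@@H](O[Si](C)(C)C(C)(C)C)C/C=C(\C)C[C@H]1OCc2ccc(OC)cc2 | intermediate
29 | 12,6α-lactol (C12 epimers) | C1C(O)O[C@@H]2/C=C(/C)[C@@H](O[Si](C)(C)C(C)(C)C)C/C=C(\C)C[C@@H](OCc3ccc(OC)cc3)[C@@H]12 | intermediate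
30 | 3β-(tert-butyldimethylsilyloxy)-8β-(4-methoxybenzyloxy)germacra-1(10)E,4Z-dien-12,6α-olide | C1C(=O)O[C@@H]2/C=C(/C)[C@@H](O[Si](C)(C)C(C)(C)C)C/C=C(\C)C[C@@H](OCc3ccc(OC)cc3)[C@@H]12 | intermediate
31 | lithium enolate of 30 | C1=C(O[Li])O[C@@H]2/C=C(/C)[C@@H](O[Si](C)(C)C(C)(C)C)C/C=C(\C)C[C@@H](OCc3ccc(OC)cc3)[C@@H]12 | intermediate
32 | 13-dimethylamino-11,13-dihydro lactone (Mannich base, C11 epimers) | CN(C)CC1C(=O)O[C@@H]2/C=C(/C)[C@@H](O[Si](C)(C)C(C)(C)C)C/C=C(\C)C[C@@H](OCc3ccc(OC)cc3)[C@@H]12 | intermediate
33 | 13-trimethylammonio lactone iodide | C[N+](C)(C)CC1C(=O)O[C@@H]2/C=C(/C)[C@@H](O[Si](C)(C)C(C)(C)C)C/C=C(\C)C[C@@H](OCc3ccc(OC)cc3)[C@@H]12.[I-] | intermediate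
34 | 3β-(tert-butyldimethylsilyloxy)-8β-(4-methoxybenzyloxy)germacra-1(10)E,4Z,11(13)-trien-12,6α-olide | C=C1C(=O)O[C@@H]2/C=C(/C)[C@@H](O[Si](C)(C)C(C)(C)C)C/C=C(\C)C[C@@H](OCc3ccc(OC)cc3)[C@@H]12 | intermediate
35 | 3β-hydroxy-8β-(4-methoxybenzyloxy)germacra-1(10)E,4Z,11(13)-trien-12,6α-olide | C=C1C(=O)O[C@@H]2/C=C(/C)[C@@H](O)C/C=C(\C)C[C@@H](OCc3ccc(OC)cc3)[C@@H]12 | intermediate
36 | 3β-benzoyloxy-8β-(4-methoxybenzyloxy)germacra-1(10)E,4Z,11(13)-trien-12,6α-olide | C=C1C(=O)O[C@@H]2/C=C(/C)[C@@H](OC(=O)c3ccccc3)C/C=C(\C)C[C@@H](OCc3ccc(OC)cc3)[C@@H]12 | intermediate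
37 | 3β-benzoyloxy-8β-hydroxygermacra-1(10)E,4Z,11(13)-trien-12,6α-olide | C=C1C(=O)O[C@@H]2/C=C(/C)[C@@H](OC(=O)c3ccccc3)C/C=C(\C)C[C@@H](O)[C@@H]12 | intermediate
38 | angelic acid | C/C=C(/C)C(=O)O | starting material
39 | (Z)-2-methylbut-2-en-1-ol | C/C=C(/C)CO | intermediate
40 | [(2S,3R)-2,3-dimethyloxiran-2-yl]methanol | OC[C@]1(C)O[C@@H]1C | intermediate
41 | (2R,3R)-2,3-dimethyloxirane-2-carbaldehyde | O=C[C@]1(C)O[C@@H]1C | intermediate
42 | (2R,3R)-2,3-dimethyloxirane-2-carboxylic acid | OC(=O)[C@]1(C)O[C@@H]1C | intermediate
43 | (2R,3R)-2,3-dimethyloxirane-2-carboxylic 2,4,6-trichlorobenzoic anhydride | O=C(OC(=O)c1c(Cl)cc(Cl)cc1Cl)[C@]1(C)O[C@@H]1C | intermediate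
44 | 3β-benzoyloxy-8β-[(2R,3R)-2,3-dimethyloxirane-2-carbonyloxy]germacra-1(10)E,4Z,11(13)-trien-12,6α-olide | C=C1C(=O)O[C@@H]2/C=C(/C)[C@@H](OC(=O)c3ccccc3)C/C=C(\C)C[C@@H](OC(=O)[C@]3(C)O[C@@H]3C)[C@@H]12 | intermediate
45 | CNP0324463.6 | C=C1C(=O)O[C@@H]2/C=C(/C)[C@@H](OC(=O)c3ccccc3)C[C@H]3O[C@]3(C)C[C@@H](OC(=O)[C@]3(C)O[C@@H]3C)[C@@H]12 | target

## Step count and risk

Total: 23 steps. Longest linear sequence: 16 steps (steps 1–5, 10–18, 22, 23), from (R)-carvone.

Least certain steps:

Key step 11. Three things may go wrong. The enolate may lose 4-methoxybenzyl oxide by β-elimination once the ring relaxes. Protonation at C7 may occur on both faces if the enolate unit turns through the ring before the quench. The alkoxide may fragment instead of rearranging. The fallback is the neutral silyloxy variant. It sets out from 22, which is silylated at the tertiary hydroxyl (trimethylsilyl triflate, 2,6-lutidine) to the C6 trimethylsilyl ether F1. Thermolysis of F1 in a sealed, base-washed vessel near 200 °C should pass through the same chair to the ten-membered trimethylsilyl enol ether F2. No enolate is present, so β-elimination cannot occur. Protodesilylation of F2 with buffered fluoride and acetic acid at −78 °C returns to 25, and the proton source can be varied there to control C7.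

Step 10. Facial selectivity at the carbonyl is the main doubt: addition syn to the isopropenyl group is possible, because axial attack on the half-chair with equatorial isopropenyl competes. Enolisation of 7, or loss of lithium alkoxide from 20 before addition, would lower conversion. The fallback uses the other epimer instead of discarding it. It sets out from 7 and 21, which then give the C6-epimeric carbinol F3 (alkenyl groups cis). Under the conditions of step 11, its alkoxide can keep C2 equatorial on the pericyclic chair only with the isopropenyl group axial on the cyclohexene. The sense of that chair is still fixed by C1, so the same E olefin and the same C8 configuration result, now through the potassium enolate F4 in which C5 and C8 are cis. Protonation of F4 at C7, or equilibration next to the ketone if needed, returns to 25.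

Step 9. Zirconium may bond to the oxygen-bearing carbon instead of C7, or the benzyl-type alkynyl ether may rearrange before it is hydrometalated. The fallback gives up hydrometalation. It sets out from 17, which is semi-hydrogenated (H2, Lindlar catalyst) to the Z enol ether F5. Addition of bromine gives the dibromide F6, and dehydrobromination with DBU gives the E bromide F7 together with its geometric isomer. Elimination is not expected to favour F7, so the isomers must be separated. Bromine–lithium exchange of F7 with t-BuLi at −78 °C returns to 20.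

Step 5. Hydrogen abstraction may occur at the silyloxy-bearing C3–H or at the allylic positions of the isopropenyl group, and the enone may be over-oxidised. The fallback replaces C–H oxidation by an oxidative transposition. It sets out from 6, whose ring olefin is epoxidised with a peracid anti to the silyloxy group to give the epoxide F8. Sodium phenylselenide opens F8 at the secondary carbon to the hydroxy selenide F9. Oxidation with H2O2 and selenoxide elimination give the tertiary allylic alcohol F10. Pyridinium chlorochromate then effects the 1,3-oxidative transposition of F10 to 7.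

Step 23. The peracid may attack both faces of C1=C10 if both rotamers of the E olefin are populated, and C4=C5 may compete to a small extent. The fallback replaces substrate control by reagent control. It sets out from 44 and uses a chiral dioxirane (Shi epoxidation: fructose-derived ketone, KHSO5, buffered MeCN/water), the ketone enantiomer being chosen for the required face. It returns to 45 without new intermediates.

## Further compounds

F1 | step 11 | C6 trimethylsilyl ether of 22 | C=C(C)[C@H]1C[C@H](O[Si](C)(C)C(C)(C)C)C(C)=C[C@]1(O[Si](C)(C)C)/C(CCO[Si](C)(C)C(C)(C)C)=C/OCc2ccc(OC)cc2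
F2 | step 11 | ten-membered 6-trimethylsilyl enol ether (C6=C7, C5 and C8 trans; 1(10)E,4Z) | CC(C)(C)[Si](C)(C)OCC/C1=C(O[Si](C)(C)C)\C=C(\C)[C@@H](O[Si](C)(C)C(C)(C)C)C/C=C(\C)C[C@H]1OCc2ccc(OC)cc2
F3 | step 10 | C6 epimer of 22 (alkenyl groups cis) | C=C(C)[C@H]1C[C@H](O[Si](C)(C)C(C)(C)C)C(C)=C[C@@]1(O)/C(CCO[Si](C)(C)C(C)(C)C)=C/OCc2ccc(OC)cc2
F4 | step 10 | ten-membered potassium enolate with C5 and C8 cis | CC(C)(C)[Si](C)(C)OCC/C1=C([O-])/C=C(/C)[C@@H](O[Si](C)(C)C(C)(C)C)C/C=C(\C)C[C@H]1OCc2ccc(OC)cc2.[K+]
F5 | step 9 | (Z)-tert-butyl{[4-(4-methoxybenzyloxy)but-3-en-1-yl]oxy}dimethylsilane | CC(C)(C)[Si](C)(C)OCC/C=C\OCc1ccc(OC)cc1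
F6 | step 9 | tert-butyl{[3,4-dibromo-4-(4-methoxybenzyloxy)butyl]oxy}dimethylsilane | CC(C)(C)[Si](C)(C)OCCC(Br)C(Br)OCc1ccc(OC)cc1
F7 | step 9 | (E)-tert-butyl{[3-bromo-4-(4-methoxybenzyloxy)but-3-en-1-yl]oxy}dimethylsilane | Br/C(CCO[Si](C)(C)C(C)(C)C)=C/OCc1ccc(OC)cc1
F8 | step 5 | ring epoxide of 6 (epoxide trans to silyloxy) | C=C(C)[C@H]1C[C@H](O[Si](C)(C)C(C)(C)C)[C@@]2(C)O[C@H]2C1
F9 | step 5 | trans-hydroxy phenylselenide from F8 | C=C(C)[C@H]1C[C@H](O[Si](C)(C)C(C)(C)C)[C@@](C)(O)[C@H]([Se]c2ccccc2)C1
F10 | step 5 | tertiary allylic alcohol from F9 | C=C(C)[C@H]1C[C@H](O[Si](C)(C)C(C)(C)C)[C@@](C)(O)C=C1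
F0 | step 23 | none | none
A1 | alternative 1 | 11,13-dihydro target (saturated trans-fused lactone) | C1C(=O)O[C@@H]2/C=C(/C)[C@@H](OC(=O)c3ccccc3)C[C@H]3O[C@]3(C)C[C@@H](OC(=O)[C@]3(C)O[C@@H]3C)[C@@H]12
A2 | alternative 2 | cis-anti-cis tricyclic photoadduct (cyclobutane C1, C4, C5, C10) | C[C@@]12[C@@H](O[Si](C(C)C)(C(C)C)C(C)C)C[C@@H]1[C@@]3(C)C[C@@H](O[Si](C)(C)C(C)(C)C)[C@@H](CC(=O)OC(C)(C)C)C(=O)[C@H]32
A3 | alternative 3 | 8-oxo core with methylene lactone, epoxide and C3 benzoate | C=C1C(=O)O[C@@H]2/C=C(/C)[C@@H](OC(=O)c3ccccc3)C[C@H]3O[C@]3(C)CC(=O)[C@@H]12
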